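Start from the plateaus.

| setting | alder | maple | oak | flask |
|---|---|---|---|---|
| X | 0.13 M | 0.13 M | 0.13 M | 0.13 M |
| Q | 2 equiv (fed, over 20 s) | 2 equiv (fed, over 20 s) | 2 equiv (fed, over 20 s) | 2.00 equiv (fed, over 20 s) |
| Eb | 0.039 M | 0.039 M | 0.058 M | 0.0390 M |
| E | 3.4 mol% | 7.5 mol% | 5 mol% | 5 mol% |
| remark | run made earlier; the fed solution adds 0.10 times the starting volume | run made earlier; the fed solution adds 0.10 times the starting volume | run made earlier; the fed solution adds 0.10 times the starting volume | the fed solution adds 0.10 times the starting volume |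
| time |  |  |  | 2.0 h |

| run | time / min | X / % | Wu / % |
|---|---|---|---|
| alder | 10.0 | 56.4 | 5.8 |
| alder | 20.0 | 57.1 | 6.8 |
| alder | 30.0 | 56.8 | 6.1 |
| alder | 60.0 | 56.3 | 6.4 |
| alder | 120 | 56.7 | 5.8 |
| maple | 25.0 | 44.8 | 8.9 |
| maple | 50.0 | 45.2 | 9.5 |
| maple | 80.0 | 45.4 | 9.7 |
| maple | 90.0 | 44.3 | 8.7 |
| maple | 120 | 44.2 | 9.7 |
| oak | 10.0 | 38.5 | 6.9 |
| oak | 30.0 | 37.8 | 6.8 |
| oak | 60.0 | 38.6 | 7.2 |
| oak | 80.0 | 37.4 | 7.4 |
| oak | 120 | 36.7 | 7.9 |

(readings scatter by 0.5 percentage points)

- in percentages every species weighs as the X in it: one Lx counts as two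
- charges are per starting volume, the dose included; the dosed solution carries all of it
- the numbers in the tables scatter with a standard deviation of 0.5 percentage points
- reactions considered so far: E -> 2 G; X + G -> Wy + D; Q + D -> Wu + Z; X + Z -> Qa + D; D -> J; 2 D -> Lx; Q + Wu -> Q.Wu; X + Eb -> X.Eb; 2 Q -> Q2

* conversion of X at 2.0 h
* amount of Wu at 2.0 h, in percent of the X charged

1. Read the plateaus. In the alder run X stands at 56.4 % after 10.0 min and 56.7 % after 120 min, against a scatter of 0.5 percentage points. So you take the mean of each run's 5 readings as its end state. That gives conversions of 43.3 % for alder, 55.2 % for maple and 62.2 % for oak.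

2. Charge the toll. Suppose Eb takes X one for one until Eb, the limiting reagent of that step, is used up. The share of X lost this way is c(Eb)/c(X) at the charge, 30.0 % for this flask and for alder and maple: call it the Eb toll.

3. Subtract it. The chain part left over is 13 points for alder at 3.4 mol% of E and 25 points for maple at 7.5 mol%.

4. Interpolate to this flask's 5 mol%. A straight line gives a chain part of 18 points, so I commit to a conversion of 48.0 %. The same line through the mean Wu of alder and maple gives 7.40 %.

5. Reforge the weak link, the toll. Oak has more Eb at this flask's loading of E, and its toll is 44.6 %. That leaves oak a chain part of 18 points, a gap of 0.39 points from step 4 against a scatter of 0.5 points.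

The forecast gives a conversion of 48.1 % and 7.5 % of Wu, its Wu above my line; it reads “Eb appears to remove X one-for-one”.

This flask gives 48.0 % conversion and 7.45 % of Wu at 2.0 h, and both forecast values are right within the tolerance.

    E → 2 G (k = 0.0220 /s)
    X + G → Wy + D (k = 1.10 × 10⁵ /M/s)
    Q + D → Wu + Z (k = 2300 /M/s)
    X + Z → Qa + D (k = 11000 /M/s)
    D → J (k = 36.0 /s)
    2 D → Lx (k = 5.80 × 10⁷ /M/s)
    Q + Wu → Q.Wu (k = 0.00950 /M/s)
    X + Eb → X.Eb (k = 0.350 /M/s)
    2 Q → Q2 (k = 0.390 /M/s)

At that time this flask holds X.Eb at 30.0 %, which is the toll of 30.0 %, with 0 % of its Eb left and 52 % of its X. Now take a neighbour flask, made like this flask but with 0.033 M of X. Its toll is 118 %, more than the whole X charged. That neighbour flask ends with X at 0 %, X.Eb at 83.3 % and 29.5 % of its Eb left.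

The runs stem from a simulated flask with made-up constants; the scatter is artificial.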